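## Structural features

The target is a linear oligolignol with five aromatic rings (A to E). Its centre is a C2-symmetric exo,exo-2,6-diaryl-3,7-dioxabicyclo[3.3.0]octane (the syringaresinol core) whose aryl groups are the 4-oxy-3,5-dimethoxyphenyl rings C and D. The ring C oxygen is bonded to Cβ2 of unit 2, a threo (αR,βR) arylglycerol whose Cα2 carries guaiacyl ring B. The ring B oxygen is in turn bonded to Cβ1 of unit 1, an erythro (αR,βS) arylglycerol capped by ring A. The ring D oxygen is bonded to Cβ3 of unit 3, an erythro (αS,βR) arylglycerol capped by ring E. There are ten stereocentres: four contiguous ones in the cis-fused core (7R,8S,7'R,8'S) and three vicinal Cα/Cβ pairs that are separated by aromatic rings, so no pair can control another. The fragile parts are the five benzylic C–O bonds para to oxygen (Cα1, Cα2, Cα3, C-7, C-7'), which ionise in acid and are cleaved by hydrogenolysis, the free phenols, and any α-aryloxy carbonyl intermediate, which can epimerise or lose the β-oxygen. The real difficulty is to place one threo unit and two erythro units of opposite absolute sense on a symmetric core that must be desymmetrised. The key step uses the fact that rings A and E are the same 4-hydroxy-3-methoxyphenyl group, each on an erythro carbinol (Cα1, Cα3) next to an aryloxy-bearing carbon (Cβ1 on the ring B oxygen, Cβ3 on the ring D oxygen) of mirror-image configuration.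

## Logic of the disconnections

27 ⇒ 26 ⇒ 25. Only protecting-group bonds are cut: four O–Si bonds (two phenolic, two at Cγ1 and Cγ3) and the two ketal C–O bonds on unit 2. They come last because free phenols and a free 1,3-diol would consume the organometallic reagent and would not survive the oxidation before it. Nothing is gained in skeleton. The demand is that no benzylic C–O bond ionises, so the ketal is opened with weak aqueous acid while the phenols are still silylated, and the silyl groups then leave with buffered fluoride.

25 ⇒ 20 + two molecules of 24. The bonds Cα1–ring A and Cα3–ring E are cut together. The two chain ends are identical in constitution and mirror images in local configuration, so one achiral aryl nucleophile can serve both. This removes two rings and two stereocentres in one operation. The forward step must give 1,2-anti induction at both formyl groups without epimerising the α-aryloxy aldehydes. The configurations of 20 and 25 were checked centre by centre against the target string and agree with it. The Cγ silyl group is chosen as tert-butyldiphenylsilyl: it is bulky and non-coordinating, and it does not migrate between the two primary oxygens of the arm, a migration that would racemise Cβ1 and Cβ3 at the stage of 18 and 19.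

24 ⇒ 23 ⇒ 22 ⇒ 21. The C–Ti, C–Li and O–Si bonds are cut back to a bromophenol. The titanium reagent has to be made in the flask from the aryllithium; the phenol needs a silyl group that leaves in the last step.

20 ⇒ 19 ⇒ 18. These are changes of oxidation level and protection only: the two formyl groups come from primary alcohols, and the ketal comes from the free 1,3-diol of unit 2. The demand is that the ketal forms only on the one true 1,3-diol and that the oxidation is non-basic.

18 ⇒ 17 ⇒ 16 ⇒ 11 + 15. After returning the three primary alcohols to acyl groups (one imide, two methyl esters), the Cα2–Cβ2 bond is cut. This is the only C–C bond of unit 2 that joins two large pieces, and an auxiliary-controlled syn-aldol gives the threo relation and the absolute configuration together. Both arms are already present as esters, so a single hydride step later converts all three carbonyl groups. The enolisation must be selective for the imide in the presence of two esters.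

15 ⇒ 14 + 13, and 13 ⇒ 12. The ring B O–Cβ1 bond is cut. Attaching the arm to the aldehyde before the aldol means ring B never needs a phenol protecting group. The forward step must invert the carbinol carbon of 13 cleanly.

11 ⇒ 8 + 10, and 10 ⇒ 9. The ring D O–Cβ3 bond is cut in the same way, with the enantiomeric hydroxy ester. The hindered 2,6-dimethoxyphenol of 8 must act as the nucleophile, again with inversion.

8 ⇒ 5 + 7, and 7 ⇒ 6. The ring C O–CH2 bond is cut. This alkylation is also the desymmetrisation of 5, so no separate mono-protection and deprotection are needed. The price is a statistical mono-alkylation with recycling of 5.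

5 ⇒ 4 ⇒ 3 ⇒ 2 ⇒ 1. The C-8–C-8' bond and the two C-7–O bonds of the core are cut at its C2 axis, leading to two molecules of 3. The whole core then comes from one oxidative dimerisation. The demand is that the racemate 4 must be resolved, which costs half of the material at an early and cheap stage.

## Other disconnections considered

Alternative 1: The cut lies inside the core, at the bis-lactone oxidation level: the bonds C-1–C-2 and C-5–C-6 of the dioxabicyclo[3.3.0]octane and the two ring C–O bonds. In the forward step the bis(dibutylboron enolate) of the succinyl bis-imide A1 would add to two molecules of the aldehyde A2, and each aldolate oxygen would acylate the far imide carbonyl to give the dilactone A3 with loss of both auxiliaries.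
- In its favour: one auxiliary would set all four core stereocentres in one operation, and the syn-aldol topology maps onto the exo-aryl, cis-fused bicycle. No material is lost to a resolution, so on absolute stereocontrol of the core it is the better plan. In its use of the C2 axis it is the equal of the dimerisation 3 → 4.
- Against it: enolising both adjacent α-carbons of a succinyl unit is not secured. If lactonisation follows the first aldol, the second nucleophile is a lactone enolate without auxiliary control.
- A3 is still three operations from the diphenol (reduction to the tetraol, ring closure at the primary carbons, debenzylation beside benzylic ethers). The product is again a symmetric diphenol that needs the same statistical mono-alkylation.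
- Comparison: it replaces a radical coupling under thermodynamic control by an auxiliary-controlled polar sequence. It is longer by about three steps to 5 and leaves the three arylglycerol units untouched.

Alternative 2: The cut removes C-1–C-5 and O-7–C-6 of the core and leads back to the open-chain epoxy cinnamyl ether A4. In the forward step Cp2TiCl (trivalent titanium) would open the epoxide homolytically to the C-1 radical, 5-exo addition to the cinnamyl double bond would form C-1–C-5, the benzylic C-6 radical would be captured with iodine, and the C-8 alkoxide would close the second ring to give A5. Either epoxide epimer of A4 serves, since C-1 becomes a radical.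
- In its favour: this radical cascade is an established route to furofuran lignans, and the single carbinol centre of A4 can be set by asymmetric catalysis. A5 carries two different phenol protecting groups, so neither a resolution nor a statistical mono-alkylation is needed. On these two points it is better than the chosen plan.
- Against it: C-1 is planarised, and C-5 and C-6 rest on substrate control in a radical cyclisation and an ionic ring closure, so epimers at the aryl-bearing carbon are to be expected.
- Two different aryl building blocks and a kinetic resolution or its equivalent are needed to reach A4, which makes the differentiated core about seven to eight steps. Two equivalents of the titanium reagent are consumed, and the benzyl ether must be removed by hydrogenolysis next to the benzylic ethers of the core.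
- Comparison: the chosen plan has two steps limited to about half of the material (steps 4 and 6) but uses shorter and more predictable chemistry. From 8 onward the two plans would be the same, apart from one extra deprotection for A5.

Alternative 3: The cut is made at Cβ2–Cγ2 and Cβ3–Cγ3, removed together from the C2-symmetric bis(aryloxyacetyl) imide A6. In the forward step the bis-enolate of A6 would be alkylated twice with benzyl chloromethyl ether to give A7, the auxiliary setting both Cβ centres.
- In its favour: Cβ2 and Cβ3 are both (R), so the C2 axis of the core is kept and one enantiomer of one auxiliary serves both arms. No statistical step is needed up to A7, and the (S)-benzyl auxiliary should induce the required sense. On these points it is equal to or better than the chosen plan, which needs two enantiomeric glycerates.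
- Against it: the symmetry is used in the wrong place. Beyond A7 the arms must diverge in every respect: unit 2 needs a threo carbinol and ring B (which must itself carry unit 1), while unit 3 needs an erythro carbinol and ring E.
- The desymmetrisation is therefore only postponed to a more valuable stage and tied to two aryl additions of opposite stereochemical sense.
- Alkylation of glycolate imide enolates with a hard chloromethyl ether competes with O-alkylation and with loss of benzyloxide from the product under excess base. The Cγ benzyl ethers would have to be removed by hydrogenolysis beside five benzylic C–O bonds.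
- Comparison: the chosen plan uses the pseudo-symmetry that really exists at the chain ends and needs no differentiation there. Alternative 3 would be longer by the steps needed to build and attach ring B with unit 1 and to tell the two arms apart.

Key step: step 16

Assumption: methyl (S)- and (R)-glycerate (9, 12) are taken as catalogue compounds; they are the diazotisation and esterification products of L- and D-serine, which would add two steps per arm if they had to be made.

Remark: the racemate 4 is written as the two enantiomer strings joined by a dot.

## Steps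

Step 1
Reactants: 1 syringaldehyde
Product: 2 ethyl (E)-sinapate
Conditions: Ph3P=CHCO2Et, toluene, 100 °C
Reagents that add atoms: ethyl (triphenylphosphoranylidene)acetate, CCOC(=O)C=P(c1ccccc1)(c1ccccc1)c1ccccc1
Why: Wittig olefination with a stabilised ylide tolerates the free phenol and gives the (E)-cinnamate.

Step 2
Reactants: 2 ethyl (E)-sinapate
Product: 3 sinapyl alcohol
Conditions: iBu2AlH (4 equiv), toluene, −78 → 0 °C; aq. potassium sodium tartrate
Reagents that add atoms: none
Why: iBu2AlH reduces the unsaturated ester by 1,2-addition to the allylic alcohol; the first equivalent is consumed by the phenol.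

Step 3
Reactants: 3 sinapyl alcohol (two molecules)
Product: 4 rac-syringaresinol
Conditions: FeCl3·6H2O (2.2 equiv), acetone/H2O, rt
Reagents that add atoms: none
Why: Oxidative phenol coupling: one-electron oxidation gives phenoxyl radicals that join at C-β because both positions ortho to the oxygen are blocked by methoxy groups, and the γ-hydroxyls then add to the two benzylic carbons and close both tetrahydrofuran rings. The cis-fused exo,exo-diaryl bicycle is the favoured relative configuration and the product is racemic.

Step 4
Reactants: 4 rac-syringaresinol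
Product: 5 (7R,7'R,8S,8'S)-syringaresinol
Conditions: preparative SFC, amylose tris(3,5-dimethylphenylcarbamate) phase, CO2/MeOH, 35 °C
Reagents that add atoms: none
Why: Resolution by chromatography on a chiral stationary phase; the rigid C2-symmetric diaryl bicycle should be well discriminated by a polysaccharide carbamate phase. The fraction is assigned by the sign of its optical rotation against the known enantiomers, and this step fixes the four core stereocentres of the target.

Step 5
Reactants: 6 (S)-4-benzyloxazolidin-2-one
Product: 7 (S)-4-benzyl-3-(bromoacetyl)oxazolidin-2-one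
Conditions: n-BuLi, THF, −78 °C; BrCH2COBr, −78 → 0 °C
Reagents that add atoms: bromoacetyl bromide, O=C(Br)CBr
Why: N-acylation of the lithiated oxazolidinone; the acyl bromide carbon reacts much faster than the CH2Br carbon at low temperature.

Step 6
Reactants: 5 (7R,7'R,8S,8'S)-syringaresinol; 7 (S)-4-benzyl-3-(bromoacetyl)oxazolidin-2-one (0.6 equiv)
Product: 8 mono-glycolate imide of the core (ring C oxygen alkylated; ring D phenol free)
Conditions: K2CO3, acetone, rt; unreacted 5 recovered and recycled
Reagents that add atoms: none
Why: Williamson ether synthesis: the α-bromo imide is an activated SN2 electrophile, so the hindered phenoxide should be alkylated faster than it attacks the imide carbonyl. The two phenols of 5 are equivalent, so only one mono-ether can form, and a deficit of 7 keeps the bis-ether low.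

Step 7
Reactants: 9 methyl (S)-glycerate
Product: 10 methyl (2S)-3-(tert-butyldiphenylsilyloxy)-2-hydroxypropanoate
Conditions: TBDPSCl (1.05 equiv), imidazole, CH2Cl2, 0 °C
Reagents that add atoms: tert-butylchlorodiphenylsilane, CC(C)(C)[Si](Cl)(c1ccccc1)c1ccccc1
Why: Selective silylation of the primary hydroxyl; the secondary α-hydroxy ester oxygen is hindered and less nucleophilic.

Step 8
Reactants: 8 mono-glycolate imide of the core; 10 methyl (2S)-3-(tert-butyldiphenylsilyloxy)-2-hydroxypropanoate
Product: 11 core imide ester (ring D oxygen bonded to Cβ3 of the (R)-configured methyl 3-silyloxypropanoate arm)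
Conditions: PPh3, DIAD, THF, 0 °C → rt
Reagents that add atoms: none
Why: Mitsunobu etherification: the phenoxide displaces the phosphonium-activated α-oxygen of the hydroxy ester by SN2 with inversion, so the (S) carbinol gives (R) at Cβ3. The imide CH2 is not acidic enough to compete as a pronucleophile.

Step 9
Reactants: 12 methyl (R)-glycerate
Product: 13 methyl (2R)-3-(tert-butyldiphenylsilyloxy)-2-hydroxypropanoate
Conditions: TBDPSCl (1.05 equiv), imidazole, CH2Cl2, 0 °C
Reagents that add atoms: tert-butylchlorodiphenylsilane, CC(C)(C)[Si](Cl)(c1ccccc1)c1ccccc1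
Why: Same selective primary silylation as in step 7, in the enantiomeric series.

Step 10
Reactants: 14 vanillin; 13 methyl (2R)-3-(tert-butyldiphenylsilyloxy)-2-hydroxypropanoate
Product: 15 methyl (2S)-2-(4-formyl-2-methoxyphenoxy)-3-(tert-butyldiphenylsilyloxy)propanoate
Conditions: PPh3, DIAD, THF, 0 °C → rt
Reagents that add atoms: none
Why: Mitsunobu etherification with inversion; the acidic phenol of vanillin is a good pronucleophile, and (R) becomes (S) at the future Cβ1. Ring B thus never needs a protecting group.

Step 11
Reactants: 11 core imide ester; 15 methyl (2S)-2-(4-formyl-2-methoxyphenoxy)-3-(tert-butyldiphenylsilyloxy)propanoate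
Product: 17 syn-aldol adduct (imide with Cα2 hydroxyl; both arms as methyl esters), via Z-boron enolate 16 (not isolated)
Conditions: Bu2BOTf, iPr2NEt, CH2Cl2, −78 → 0 °C; 15, −78 → 0 °C; pH 7 buffer, MeOH, H2O2, 0 °C
Reagents that add atoms: none
Why: Evans syn-aldol: soft enolisation is selective for the imide (the esters are not enolised) and gives the Z-enolate 16, which reacts through a chair Zimmerman–Traxler transition state on the face away from the benzyl group. This sets Cα2 and Cβ2 in the syn, that is threo, relation with the absolute sense dictated by the (S)-auxiliary, both (R) in the numbering of the target.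

Step 12
Reactants: 17 syn-aldol adduct
Product: 18 tetraol (unit 2 as free 1,3-diol; both arms as 1-hydroxy-3-silyloxypropan-2-yl ethers)
Conditions: LiBH4 (excess), THF, MeOH (additive), 0 °C → rt
Reagents that add atoms: none
Why: Borohydride reduction cleaves the activated imide carbonyl, releasing the auxiliary, and reduces both methyl esters to primary alcohols in one operation. No stereocentre is touched (the descriptors of the two arm carbons change by CIP rank only), and the tert-butyldiphenylsilyl groups should not migrate.

Step 13
Reactants: 18 tetraol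
Product: 19 diol with unit 2 as acetonide
Conditions: Me2C(OMe)2 (1.5 equiv), PPTS (cat.), acetone, rt; Et3N
Reagents that add atoms: 2,2-dimethoxypropane, COC(C)(C)OC
Why: Ketalisation under thermodynamic control: only the Cα2/Cγ2 pair is a 1,3-diol and can form the six-membered ketal (threo gives the cis-4-aryl-5-aryloxy-1,3-dioxane). The two isolated primary hydroxyls stay free.

Step 14
Reactants: 19 diol with unit 2 as acetonide
Product: 20 core dialdehyde
Conditions: Dess–Martin periodinane, NaHCO3, CH2Cl2, 0 °C → rt; crude product used at once
Reagents that add atoms: none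
Why: Dess–Martin oxidation of both primary alcohols under buffered, non-basic conditions should give the α-aryloxy aldehydes without enolisation, hence without epimerisation at Cβ1 or Cβ3 or loss of the β-silyloxy group.

Step 15
Reactants: 21 4-bromo-2-methoxyphenol
Product: 22 (4-bromo-2-methoxyphenoxy)(tert-butyl)dimethylsilane
Conditions: TBSCl, imidazole, DMF, rt
Reagents that add atoms: tert-butylchlorodimethylsilane, CC(C)(C)[Si](C)(C)Cl
Why: Silylation of the phenol, so that the aryl bromide can be metalated and the group can leave with fluoride at the end.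

Step 16
Reactants: 20 core dialdehyde; 22 (4-bromo-2-methoxyphenoxy)(tert-butyl)dimethylsilane (3 equiv)
Product: 25 fully assembled protected target, via aryllithium 23 (not isolated), via aryltitanium triisopropoxide 24 (not isolated)
Conditions: 22, n-BuLi, THF, −78 °C; ClTi(OiPr)3, −78 → −40 °C; 20, −78 → −10 °C; aq. NH4Cl, aq. potassium sodium tartrate
Reagents that add atoms: none
Why: Bromine–lithium exchange on 22 gives aryllithium 23, which ClTi(OiPr)3 converts into the monoaryltitanium reagent 24; 24 binds each formyl oxygen weakly and transfers its aryl group through a compact four-centre transition state, forming the Cα1–ring A and Cα3–ring E bonds, and no ring is closed. The closest known reaction type is the non-chelation-controlled addition of organotitanium triisopropoxides to α-alkoxy aldehydes. Each new carbinol centre is controlled by the neighbouring Cβ stereocentre through a polar Felkin–Anh transition state in which the C–OAr bond lies anti to the incoming aryl group and the aryl passes the Cβ hydrogen and not the CH2OSi arm. The (S) centre Cβ1 therefore induces (R) at Cα1 and the (R) centre Cβ3 induces (S) at Cα3, so one achiral reagent delivers both erythro (1,2-anti) units although they are of opposite absolute sense. The step needs 1,2-anti selectivity at both termini and no loss of configuration at Cβ; the weak Lewis acidity of the Ti(OiPr)3 unit, the poor donor ability of the aryl ether oxygens and the bulky, non-coordinating silyl ethers disfavour a chelate, and the low basicity of 24 avoids enolisation or β-elimination of the α-aryloxy aldehydes. The reagent is chemoselective for aldehydes, so the ketal, the silyl ethers and the benzylic ethers of the core are spectators, and an excess drives both termini to completion.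

Step 17
Reactants: 25 fully assembled protected target
Product: 26 tetrasilyl ether with unit 2 as free diol
Conditions: AcOH/THF/H2O (3:1:1), rt
Reagents that add atoms: none
Why: Acid hydrolysis of the ketal proceeds through the oxocarbenium ion of the acetone unit and not through benzylic ionisation, and at this acidity and temperature the benzylic C–O bonds should stay intact. Water is the only nucleophile, so no benzylic ether can form; the tert-butyldiphenylsilyl ethers and the aryl silyl ethers are stable to aqueous acetic acid.

Step 18
Reactants: 26 tetrasilyl ether with unit 2 as free diol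
Product: 27 target CNP0316493.1
Conditions: Bu4NF, AcOH (1:1), THF, 0 °C → rt
Reagents that add atoms: none
Why: Fluoride cleaves the two aryl and the two primary O–Si bonds; buffering with acetic acid keeps the medium close to neutral, so the phenols and the benzylic carbinols are not exposed to strong base.

## Compound list

1 | syringaldehyde (4-hydroxy-3,5-dimethoxybenzaldehyde) | COc1cc(C=O)cc(OC)c1O | starting material
2 | ethyl (E)-sinapate, ethyl (E)-3-(4-hydroxy-3,5-dimethoxyphenyl)prop-2-enoate | CCOC(=O)/C=C/c1cc(OC)c(O)c(OC)c1 | intermediate
3 | sinapyl alcohol, (E)-4-(3-hydroxyprop-1-enyl)-2,6-dimethoxyphenol | COc1cc(/C=C/CO)cc(OC)c1O | intermediate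
4 | rac-syringaresinol, exo,exo-2,6-bis(4-hydroxy-3,5-dimethoxyphenyl)-3,7-dioxabicyclo[3.3.0]octane, 1:1 mixture of the (7R,7'R,8S,8'S) and (7S,7'S,8R,8'R) forms | COc1cc([C@@H]2OC[C@@H]3[C@H]2CO[C@H]3c2cc(OC)c(O)c(OC)c2)cc(OC)c1O.COc1cc([C@H]2OC[C@H]3[C@@H]2CO[C@@H]3c2cc(OC)c(O)c(OC)c2)cc(OC)c1O | intermediate
5 | (7R,7'R,8S,8'S)-syringaresinol | COc1cc([C@@H]2OC[C@@H]3[C@H]2CO[C@H]3c2cc(OC)c(O)c(OC)c2)cc(OC)c1O | intermediate
6 | (S)-4-benzyloxazolidin-2-one | O=C1N[C@@H](Cc2ccccc2)CO1 | starting material
7 | (S)-4-benzyl-3-(bromoacetyl)oxazolidin-2-one | O=C(CBr)N1[C@@H](Cc2ccccc2)COC1=O | intermediate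
8 | mono-glycolate imide: (7R,7'R,8S,8'S)-syringaresinol whose ring C oxygen carries CH2C(=O) bonded to N-3 of (S)-4-benzyloxazolidin-2-one; ring D phenol free | COc1cc([C@@H]2OC[C@@H]3[C@H]2CO[C@H]3c2cc(OC)c(O)c(OC)c2)cc(OC)c1OCC(=O)N1[C@@H](Cc2ccccc2)COC1=O | intermediate
9 | methyl (S)-glycerate, methyl (2S)-2,3-dihydroxypropanoate | COC(=O)[C@@H](O)CO | starting material
10 | methyl (2S)-3-(tert-butyldiphenylsilyloxy)-2-hydroxypropanoate | COC(=O)[C@@H](O)CO[Si](c1ccccc1)(c1ccccc1)C(C)(C)C | intermediate
11 | core imide ester: 8 whose ring D oxygen carries the (R)-1-(methoxycarbonyl)-2-(tert-butyldiphenylsilyloxy)ethyl group (Cβ3 R) | COc1cc([C@@H]2OC[C@@H]3[C@H]2CO[C@H]3c2cc(OC)c(O[C@H](CO[Si](c3ccccc3)(c3ccccc3)C(C)(C)C)C(=O)OC)c(OC)c2)cc(OC)c1OCC(=O)N1[C@@H](Cc2ccccc2)COC1=O | intermediate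
12 | methyl (R)-glycerate, methyl (2R)-2,3-dihydroxypropanoate | COC(=O)[C@H](O)CO | starting material
13 | methyl (2R)-3-(tert-butyldiphenylsilyloxy)-2-hydroxypropanoate | COC(=O)[C@H](O)CO[Si](c1ccccc1)(c1ccccc1)C(C)(C)C | intermediate
14 | vanillin (4-hydroxy-3-methoxybenzaldehyde) | COc1cc(C=O)ccc1O | starting material
15 | methyl (2S)-2-(4-formyl-2-methoxyphenoxy)-3-(tert-butyldiphenylsilyloxy)propanoate | COC(=O)[C@H](CO[Si](c1ccccc1)(c1ccccc1)C(C)(C)C)Oc1ccc(C=O)cc1OC | intermediate
16 | Z-dibutylboron enolate of 11 (enolate oxygen and ring C oxygen cis), not isolated | CCCCB(CCCC)O/C(=C\Oc1c(OC)cc([C@@H]2OC[C@@H]3[C@H]2CO[C@H]3c2cc(OC)c(O[C@H](CO[Si](c3ccccc3)(c3ccccc3)C(C)(C)C)C(=O)OC)c(OC)c2)cc1OC)N1[C@@H](Cc2ccccc2)COC1=O | intermediate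
17 | syn-aldol adduct: (S)-4-benzyloxazolidin-2-one N-acylated by the (2S,3R)-3-hydroxy-3-aryl-2-aryloxypropanoyl group; the 3-aryl group is ring B carrying the (S)-1-(methoxycarbonyl)-2-silyloxyethyl ether, the 2-aryloxy group is ring C of the core, and ring D carries the (R)-configured ester arm | COC(=O)[C@H](CO[Si](c1ccccc1)(c1ccccc1)C(C)(C)C)Oc1ccc([C@@H](O)[C@@H](C(=O)N2[C@@H](Cc3ccccc3)COC2=O)Oc2c(OC)cc([C@@H]3OC[C@@H]4[C@H]3CO[C@H]4c3cc(OC)c(O[C@H](CO[Si](c4ccccc4)(c4ccccc4)C(C)(C)C)C(=O)OC)c(OC)c3)cc2OC)cc1OC | intermediate
18 | tetraol: unit 2 as free threo (αR,βR) 1,3-diol; ring B oxygen carries (R)-1-hydroxy-3-(tert-butyldiphenylsilyloxy)propan-2-yl and ring D oxygen its (S)-configured counterpart (same spatial arrangement as in 17) | OC[C@H](CO[Si](c1ccccc1)(c1ccccc1)C(C)(C)C)Oc1ccc([C@@H](O)[C@@H](CO)Oc2c(OC)cc([C@@H]3OC[C@@H]4[C@H]3CO[C@H]4c3cc(OC)c(O[C@H](CO[Si](c4ccccc4)(c4ccccc4)C(C)(C)C)CO)c(OC)c3)cc2OC)cc1OC | intermediate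
19 | diol with unit 2 as (4R,5R)-2,2-dimethyl-1,3-dioxane (ring B at C-4, ring C oxygen at C-5); both arm hydroxyls free | OC[C@H](CO[Si](c1ccccc1)(c1ccccc1)C(C)(C)C)Oc1ccc([C@@H](OC(C)(C)OC2)[C@@H]2Oc2c(OC)cc([C@@H]3OC[C@@H]4[C@H]3CO[C@H]4c3cc(OC)c(O[C@H](CO[Si](c4ccccc4)(c4ccccc4)C(C)(C)C)CO)c(OC)c3)cc2OC)cc1OC | intermediate
20 | core dialdehyde: as 19, with ring B oxygen carrying (S)-1-formyl-2-(tert-butyldiphenylsilyloxy)ethyl (Cβ1 S) and ring D oxygen carrying (R)-1-formyl-2-(tert-butyldiphenylsilyloxy)ethyl (Cβ3 R) | O=C[C@H](CO[Si](c1ccccc1)(c1ccccc1)C(C)(C)C)Oc1ccc([C@@H](OC(C)(C)OC2)[C@@H]2Oc2c(OC)cc([C@@H]3OC[C@@H]4[C@H]3CO[C@H]4c3cc(OC)c(O[C@H](CO[Si](c4ccccc4)(c4ccccc4)C(C)(C)C)C=O)c(OC)c3)cc2OC)cc1OC | intermediate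
21 | 4-bromo-2-methoxyphenol | COc1cc(Br)ccc1O | starting material
22 | (4-bromo-2-methoxyphenoxy)(tert-butyl)dimethylsilane | COc1cc(Br)ccc1O[Si](C)(C)C(C)(C)C | intermediate
23 | 4-(tert-butyldimethylsilyloxy)-3-methoxyphenyllithium, not isolated | COc1cc([Li])ccc1O[Si](C)(C)C(C)(C)C | intermediate
24 | 4-(tert-butyldimethylsilyloxy)-3-methoxyphenyltitanium triisopropoxide, not isolated | COc1cc([Ti](OC(C)C)(OC(C)C)OC(C)C)ccc1O[Si](C)(C)C(C)(C)C | intermediate
25 | fully assembled protected target: Cα1 R, Cβ1 S, Cα2 R, Cβ2 R (acetonide), core 7R,8S,7'R,8'S, Cβ3 R, Cα3 S; Cγ1 and Cγ3 as tert-butyldiphenylsilyl ethers; ring A and ring E phenols as tert-butyldimethylsilyl ethers | COc1cc([C@@H](O)[C@H](CO[Si](c2ccccc2)(c2ccccc2)C(C)(C)C)Oc2ccc([C@@H](OC(C)(C)OC3)[C@@H]3Oc3c(OC)cc([C@@H]4OC[C@@H]5[C@H]4CO[C@H]5c4cc(OC)c(O[C@H](CO[Si](c5ccccc5)(c5ccccc5)C(C)(C)C)[C@@H](O)c5ccc(O[Si](C)(C)C(C)(C)C)c(OC)c5)c(OC)c4)cc3OC)cc2OC)ccc1O[Si](C)(C)C(C)(C)C | intermediate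
26 | tetrasilyl ether: 25 with the Cα2 and Cγ2 hydroxyls free | COc1cc([C@@H](O)[C@H](CO[Si](c2ccccc2)(c2ccccc2)C(C)(C)C)Oc2ccc([C@@H](O)[C@@H](CO)Oc3c(OC)cc([C@@H]4OC[C@@H]5[C@H]4CO[C@H]5c4cc(OC)c(O[C@H](CO[Si](c5ccccc5)(c5ccccc5)C(C)(C)C)[C@@H](O)c5ccc(O[Si](C)(C)C(C)(C)C)c(OC)c5)c(OC)c4)cc3OC)cc2OC)ccc1O[Si](C)(C)C(C)(C)C | intermediate
27 | CNP0316493.1: (7R,7'R,8S,8'S)-syringaresinol whose ring C oxygen carries the threo (αR,βR) guaiacylglycerol unit 2, itself etherified at the ring B oxygen by the erythro (αR,βS) guaiacylglycerol unit 1, and whose ring D oxygen carries the erythro (αS,βR) guaiacylglycerol unit 3 | COc1cc([C@@H](O)[C@H](CO)Oc2ccc([C@@H](O)[C@@H](CO)Oc3c(OC)cc([C@@H]4OC[C@@H]5[C@H]4CO[C@H]5c4cc(OC)c(O[C@H](CO)[C@@H](O)c5ccc(O)c(OC)c5)c(OC)c4)cc3OC)cc2OC)ccc1O | target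

## Step count and least certain steps

Total: 18 steps. Longest linear sequence: 13 steps (1, 2, 3, 4, 6, 8, 11, 12, 13, 14, 16, 17, 18). The side branches are step 5 (one step), step 7 (one step), steps 9 and 10 (two steps) and step 15 (one step).

**Step 16 (key step).** The most likely failure is incomplete 1,2-anti facial selectivity at one of the two termini. A chelated or otherwise non-Felkin transition state, involving the aryl ether and ortho-methoxy oxygens, may compete, and any epimerisation of the labile α-aryloxy aldehydes before the addition would add to it. Because two centres are formed independently, a moderate leak at each end multiplies.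

Fallback: it sets out from the crude product of step 16 (25 mixed with its carbinol epimers) and comes back at 25. Dess–Martin oxidation converges all of this material on the bis(aryl ketone) F1. Reduction with Zn(BH4)2 in Et2O at −30 °C, under chelation control between the carbonyl and the α-aryloxy oxygen, delivers hydride past the Cβ hydrogen and should give the same erythro carbinols. The stereocentres are then set by hydride delivery to a ketone and not by aryl delivery to an aldehyde.

**Step 8.** The most likely failure is sluggish SN2 attack by the hindered 2,6-dimethoxyphenol, so that the activated hydroxy ester is consumed by alkylation of the reduced azodicarboxylate instead.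

Fallback: it sets out from 10 and 8 and comes back at 11. Compound 10 is converted with Tf2O and 2,6-lutidine (CH2Cl2, −78 °C) into the triflate F2, methyl (2S)-3-(tert-butyldiphenylsilyloxy)-2-(trifluoromethylsulfonyloxy)propanoate. The potassium phenoxide of 8 (K2CO3, MeCN, 0 °C) then displaces the triflate with inversion. A preformed, highly reactive electrophile replaces the phosphonium activation in the flask.

**Step 6.** The most likely failure is over-alkylation to the bis-ether together with acyl transfer from the imide to the phenoxide. Both lower the return of a statistical step on resolved material.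

Fallback: it sets out from 5 and comes back at 8.
- Mono-alkylation of 5 with allyl bromoacetate and K2CO3 gives the mono(allyl ester) F3, which is not an acyl donor under these conditions.
- Pd(PPh3)4 (zerovalent palladium) with morpholine removes the allyl group to give the aryloxyacetic acid F4.
- Activation of F4 as the pivaloyl mixed anhydride (PivCl, Et3N, THF, −20 °C), followed by LiCl and 6, gives 8. The hindered phenol is expected to remain a spectator.

**Step 4.** The most likely failure is loss of peak separation on overloading, so that the resolution does not deliver enough material.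

Fallback: it sets out from 4 and comes back at 5.
- Esterification of 4 with (S)-2-(6-methoxynaphthalen-2-yl)propanoic acid (N,N'-dicyclohexylcarbodiimide, DMAP cat., CH2Cl2, 0 °C) gives the diastereomeric bis-esters F5 (from the wanted enantiomer) and F6 (from the other).
- These are separated by crystallisation or ordinary chromatography.
- Methanolysis of F5 with K2CO3 in MeOH at 0 °C releases 5.

## Further compounds

F1 | step 16 | bis(aryl ketone): 25 with both Cα1 and Cα3 carbinols oxidised to ketones (Cβ1 S, Cβ3 R unchanged) | COc1cc(C(=O)[C@H](CO[Si](c2ccccc2)(c2ccccc2)C(C)(C)C)Oc2ccc([C@@H](OC(C)(C)OC3)[C@@H]3Oc3c(OC)cc([C@@H]4OC[C@@H]5[C@H]4CO[C@H]5c4cc(OC)c(O[C@H](CO[Si](c5ccccc5)(c5ccccc5)C(C)(C)C)C(=O)c5ccc(O[Si](C)(C)C(C)(C)C)c(OC)c5)c(OC)c4)cc3OC)cc2OC)ccc1O[Si](C)(C)C(C)(C)C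
F2 | step 8 | methyl (2S)-3-(tert-butyldiphenylsilyloxy)-2-(trifluoromethylsulfonyloxy)propanoate | COC(=O)[C@@H](OS(=O)(=O)C(F)(F)F)CO[Si](c1ccccc1)(c1ccccc1)C(C)(C)C
F3 | step 6 | mono(allyl ester): (7R,7'R,8S,8'S)-syringaresinol with the ring C oxygen carrying CH2CO2-allyl; ring D phenol free | C=CCOC(=O)COc1c(OC)cc([C@@H]2OC[C@@H]3[C@H]2CO[C@H]3c2cc(OC)c(O)c(OC)c2)cc1OC
F4 | step 6 | aryloxyacetic acid: (7R,7'R,8S,8'S)-syringaresinol with the ring C oxygen carrying CH2CO2H; ring D phenol free | OC(=O)COc1c(OC)cc([C@@H]2OC[C@@H]3[C@H]2CO[C@H]3c2cc(OC)c(O)c(OC)c2)cc1OC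
F5 | step 4 | bis[(S)-2-(6-methoxynaphthalen-2-yl)propanoate] of (7R,7'R,8S,8'S)-syringaresinol | COc1cc([C@@H]2OC[C@@H]3[C@H]2CO[C@H]3c2cc(OC)c(OC(=O)[C@@H](C)c3ccc4cc(OC)ccc4c3)c(OC)c2)cc(OC)c1OC(=O)[C@@H](C)c1ccc2cc(OC)ccc2c1
F6 | step 4 | bis[(S)-2-(6-methoxynaphthalen-2-yl)propanoate] of (7S,7'S,8R,8'R)-syringaresinol | COc1cc([C@H]2OC[C@H]3[C@@H]2CO[C@@H]3c2cc(OC)c(OC(=O)[C@@H](C)c3ccc4cc(OC)ccc4c3)c(OC)c2)cc(OC)c1OC(=O)[C@@H](C)c1ccc2cc(OC)ccc2c1
A1 | alternative 1 | 1,4-bis[(R)-4-benzyl-2-oxooxazolidin-3-yl]butane-1,4-dione | O=C(CCC(=O)N1[C@H](Cc2ccccc2)COC1=O)N1[C@H](Cc2ccccc2)COC1=O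
A2 | alternative 1 | 4-(benzyloxy)-3,5-dimethoxybenzaldehyde | COc1cc(C=O)cc(OC)c1OCc1ccccc1
A3 | alternative 1 | (1R,2R,5R,6R)-2,6-bis(4-benzyloxy-3,5-dimethoxyphenyl)-3,7-dioxabicyclo[3.3.0]octane-4,8-dione (exo,exo) | COc1cc([C@@H]2OC(=O)[C@@H]3[C@H]2C(=O)O[C@H]3c2cc(OC)c(OCc4ccccc4)c(OC)c2)cc(OC)c1OCc1ccccc1
A4 | alternative 2 | (E)-3-[4-(tert-butyldimethylsilyloxy)-3,5-dimethoxyphenyl]allyl ether of (S)-(4-benzyloxy-3,5-dimethoxyphenyl)[(2R)-oxiran-2-yl]methanol | COc1cc([C@@H]([C@H]2CO2)OC/C=C/c2cc(OC)c(O[Si](C)(C)C(C)(C)C)c(OC)c2)cc(OC)c1OCc1ccccc1
A5 | alternative 2 | (7R,7'R,8S,8'S)-syringaresinol with one phenol as benzyl ether and the other as tert-butyldimethylsilyl ether | COc1cc([C@@H]2OC[C@@H]3[C@H]2CO[C@H]3c2cc(OC)c(O[Si](C)(C)C(C)(C)C)c(OC)c2)cc(OC)c1OCc1ccccc1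
A6 | alternative 3 | bis-glycolate imide: (7R,7'R,8S,8'S)-syringaresinol with both phenol oxygens carrying CH2C(=O) bonded to N-3 of (S)-4-benzyloxazolidin-2-one | O=C(COc1c(OC)cc([C@@H]2OC[C@@H]3[C@H]2CO[C@H]3c2cc(OC)c(OCC(=O)N3[C@@H](Cc4ccccc4)COC3=O)c(OC)c2)cc1OC)N1[C@@H](Cc2ccccc2)COC1=O
A7 | alternative 3 | C2-symmetric bis[(R)-2-aryloxy-3-benzyloxypropanoyl] imide of the core with (S)-4-benzyloxazolidin-2-one | O=C([C@@H](COCc5ccccc5)Oc1c(OC)cc([C@@H]2OC[C@@H]3[C@H]2CO[C@H]3c2cc(OC)c(O[C@H](COCc3ccccc3)C(=O)N3[C@@H](Cc4ccccc4)COC3=O)c(OC)c2)cc1OC)N1[C@@H](Cc2ccccc2)COC1=O
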